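**Plan**
1. Cuts: O-benzyl and N-tosyl on indole B come off last. Before that, N1–C7a of indole A (the 6-methoxyindole) is cut, which opens its pyrrole ring to a 2,2-diarylvinyl azide.
2. Further cuts: C–N3 (from C–Br, itself from the =CH2 of a 1,1-diarylethene), ring C–C3 of indole B (Suzuki–Miyaura), and ring C–C(=CH2) (aryllithium plus 4-methoxyacetophenone).
3. Enabling feature: in indole A the methoxy carbon C6 is para to C3a, so C3a/C4/C5/C6/C7/C7a is a 4-methoxyphenyl ring with two equivalent ortho C–H bonds. The two ring C carbons next to the vinyl carbon both carry OMe and offer nitrogen no C–H bond.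
4. Forward: indole B is bought intact and converted to its 3-boronate. Ring C is dibrominated, joined to the anisylethene unit and then to indole B. Bromide and azide follow, and the pyrrole ring of indole A is the only ring made.
5. Stereochemistry: the target has no stereocentre. The alkene geometry and the azirine stereocentre are transient and vanish in the key step. The aryl–indolyl axes are taken as freely rotating.

Key step: step 9

Assumption: the vinyl bromide and the vinyl azide are expected as E/Z mixtures and are carried on unseparated. Names and SMILES show the E isomer (bromine or azide cis to the 4-methoxyphenyl ring). This is harmless because both isomers lose N2 to the same azirine. Tosyl means 4-methylbenzenesulfonyl.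

**Step 1**
Reactants: 1 5-(benzyloxy)-1H-indole
Product: 2 5-(benzyloxy)-3-iodo-1H-indole
Conditions: NIS (1.05 equiv), DMF, 0 °C → rt, dark
Reagents that add atoms: N-iodosuccinimide, O=C1CCC(=O)N1I
Why: Electrophilic aromatic iodination takes place at C3, the enamine-like and most nucleophilic carbon of an N–H indole, faster than on the benzyloxy-activated benzo ring.

**Step 2**
Reactants: 2 5-(benzyloxy)-3-iodo-1H-indole
Product: 3 5-(benzyloxy)-3-iodo-1-tosyl-1H-indole
Conditions: NaH (1.2 equiv), DMF, 0 °C; TsCl (1.1 equiv), 0 °C → rt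
Reagents that add atoms: p-toluenesulfonyl chloride, Cc1ccc(cc1)S(=O)(=O)Cl
Why: N-Sulfonylation of the sodium indolide is routine, stabilises the sensitive 3-iodoindole and masks N–H for the palladium, copper and rhodium steps that follow.

**Step 3**
Reactants: 3 5-(benzyloxy)-3-iodo-1-tosyl-1H-indole
Product: 4 5-(benzyloxy)-3-(4,4,5,5-tetramethyl-1,3,2-dioxaborolan-2-yl)-1-tosyl-1H-indole
Conditions: B2pin2 (1.3 equiv), PdCl2(dppf) (5 mol %), KOAc (3 equiv), 1,4-dioxane, 85 °C
Reagents that add atoms: bis(pinacolato)diboron, CC1(C)OB(OC1(C)C)B1OC(C)(C)C(C)(C)O1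
Why: Miyaura borylation of an aryl iodide, well established for 3-iodo-1-sulfonylindoles, uses a base (KOAc) too weak to start homocoupling or to cleave the sulfonamide.

**Step 4**
Reactants: 5 1,2,4,5-tetramethoxybenzene
Product: 6 1,4-dibromo-2,3,5,6-tetramethoxybenzene
Conditions: Br2 (2.1 equiv), CH2Cl2, 0 °C → rt
Reagents that add atoms: bromine, BrBr
Why: Twofold electrophilic aromatic bromination can only hit the two remaining C–H positions of 5, which are para to each other and strongly activated, so a single dibromide should result if the mixture is kept cold and dry to avoid oxidative demethylation.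

**Step 5**
Reactants: 6 1,4-dibromo-2,3,5,6-tetramethoxybenzene; 7 4-methoxyacetophenone
Product: 10 1-bromo-2,3,5,6-tetramethoxy-4-[1-(4-methoxyphenyl)ethenyl]benzene, via aryllithium 8 (not isolated), via tertiary alcohol 9 (not isolated)
Conditions: n-BuLi (1.0 equiv), THF, –78 °C; 7 (1.1 equiv), –78 °C → rt; then aq. HCl (3 M), rt → 40 °C
Reagents that add atoms: none
Why: Bromine–lithium exchange with one equivalent of n-BuLi should stop at the monolithio arene 8, whose 1,2-addition to ketone 7 gives the doubly benzylic carbinol 9 (racemic, stereocentre lost at once), and the acid quench ionises it to an anisyl-stabilised cation that loses a methyl proton (E1 dehydration).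

**Step 6**
Reactants: 10 1-bromo-2,3,5,6-tetramethoxy-4-[1-(4-methoxyphenyl)ethenyl]benzene; 4 5-(benzyloxy)-3-(4,4,5,5-tetramethyl-1,3,2-dioxaborolan-2-yl)-1-tosyl-1H-indole
Product: 11 5-(benzyloxy)-3-{2,3,5,6-tetramethoxy-4-[1-(4-methoxyphenyl)ethenyl]phenyl}-1-tosyl-1H-indole
Conditions: Pd(OAc)2 (5 mol %), SPhos (10 mol %), K3PO4 (3 equiv), toluene/H2O (10:1), 100 °C
Reagents that add atoms: none
Why: Suzuki–Miyaura coupling with the bulky, electron-rich biarylphosphine SPhos is the standard answer to electron-rich aryl bromides with two ortho substituents, while the 1,1-disubstituted alkene is a poor Heck acceptor and tosyl tolerates K3PO4.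

**Step 7**
Reactants: 11 5-(benzyloxy)-3-{2,3,5,6-tetramethoxy-4-[1-(4-methoxyphenyl)ethenyl]phenyl}-1-tosyl-1H-indole
Product: 12 5-(benzyloxy)-3-{4-[(E)-2-bromo-1-(4-methoxyphenyl)ethenyl]-2,3,5,6-tetramethoxyphenyl}-1-tosyl-1H-indole
Conditions: NBS (1.05 equiv), CH2Cl2, 0 °C → rt, dark
Reagents that add atoms: N-bromosuccinimide, O=C1CCC(=O)N1Br
Why: Electrophilic bromination followed by proton loss (addition–elimination, the classical conversion of 1,1-diarylethenes into 2-bromo-1,1-diarylethenes) should be chemoselective because the anisyl-conjugated alkene is far more nucleophilic than the N-sulfonylindole or any of the ether-bearing arenes.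

**Step 8**
Reactants: 12 5-(benzyloxy)-3-{4-[(E)-2-bromo-1-(4-methoxyphenyl)ethenyl]-2,3,5,6-tetramethoxyphenyl}-1-tosyl-1H-indole
Product: 13 3-{4-[(E)-2-azido-1-(4-methoxyphenyl)ethenyl]-2,3,5,6-tetramethoxyphenyl}-5-(benzyloxy)-1-tosyl-1H-indole
Conditions: NaN3 (2 equiv), CuI (10 mol %), N,N'-dimethylethylenediamine (20 mol %), sodium ascorbate (10 mol %), DMSO/H2O (5:1), 65 °C, dark
Reagents that add atoms: sodium azide, [Na+].[N-]=[N+]=[N-]
Why: Ullmann-type copper-catalysed halide–azide exchange at an sp2 carbon is known for alkenyl halides with a diamine ligand and ascorbate, proceeds with retention of whatever geometry is present and is run below the temperature at which vinyl azides lose N2.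

**Step 9**
Reactants: 13 3-{4-[(E)-2-azido-1-(4-methoxyphenyl)ethenyl]-2,3,5,6-tetramethoxyphenyl}-5-(benzyloxy)-1-tosyl-1H-indole
Product: 15 5-(benzyloxy)-3-[2,3,5,6-tetramethoxy-4-(6-methoxy-1H-indol-3-yl)phenyl]-1-tosyl-1H-indole, via 2H-azirine 14 (not isolated)
Conditions: Rh2(O2CC3F7)4 (5 mol %), 4 Å MS, xylene (0.02 M), 120 °C, Ar
Reagents that add atoms: none
Why: On heating the azide loses N2 to give the racemic 2,2-diaryl-2H-azirine 14, whose strained benzhydrylic C2–N bond is reopened, thermally or after coordination of nitrogen to the Lewis-acidic dirhodium core, to a vinylnitrene or its rhodium nitrenoid. The closest known reactions are the pyrolysis of beta-styryl azides to indoles, the Hemetsberger indole synthesis and the dirhodium-carboxylate-catalysed isomerisation of 2-aryl-2H-azirines to indoles. The pyrrole ring closes by a five-centre electrocyclisation over N1, C2, C3, C3a and C7a (formally 5-endo-trig), and a 1,5-hydrogen shift from C7a to N1 restores aromaticity. No stereocentre is created, the stereocentre of 14 disappears on ring opening, and because both nitrene rotamers can fall back to the same azirine the E/Z composition of 13 does not matter. The step needs selectivity between the two aryl groups and between the two ortho sites of the anisyl ring: ring C bears methoxy on both carbons flanking the vinyl carbon, so closure there could not rearomatise and reverts, and the two ortho C–H bonds of the 4-methoxyphenyl ring are related by symmetry, so only the 6-methoxy isomer can arise. High dilution suppresses bimolecular azirine and nitrene chemistry, and the catalyst is there to favour closure over hydrogen migration.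

**Step 10**
Reactants: 15 5-(benzyloxy)-3-[2,3,5,6-tetramethoxy-4-(6-methoxy-1H-indol-3-yl)phenyl]-1-tosyl-1H-indole
Product: 16 5-(benzyloxy)-3-[2,3,5,6-tetramethoxy-4-(6-methoxy-1H-indol-3-yl)phenyl]-1H-indole
Conditions: Mg turnings (10 equiv), MeOH/THF (3:1), sonication, rt
Reagents that add atoms: none
Why: Dissolving-metal (single-electron) cleavage of the N–S bond by Mg in MeOH is a standard detosylation of indoles and leaves the benzyl ether, the aryl methyl ethers and both indole rings untouched.

**Step 11**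
Reactants: 16 5-(benzyloxy)-3-[2,3,5,6-tetramethoxy-4-(6-methoxy-1H-indol-3-yl)phenyl]-1H-indole
Product: 17 3-[2,3,5,6-tetramethoxy-4-(6-methoxy-1H-indol-3-yl)phenyl]-1H-indol-5-ol (CNP0234672.0)
Conditions: H2 (1 atm), 10% Pd/C, EtOAc/MeOH (1:1), rt
Reagents that add atoms: none
Why: Catalytic hydrogenolysis cleaves only the benzylic C–O bond, since indoles and aryl methyl ethers are inert to Pd/C at atmospheric pressure and room temperature.

**Compound list**
1 | 5-(benzyloxy)-1H-indole | c1ccc(COc2ccc3[nH]ccc3c2)cc1 | starting material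
2 | 5-(benzyloxy)-3-iodo-1H-indole | Ic1c[nH]c2ccc(OCc3ccccc3)cc12 | intermediate
3 | 5-(benzyloxy)-3-iodo-1-tosyl-1H-indole | Cc1ccc(cc1)S(=O)(=O)n1cc(I)c2cc(OCc3ccccc3)ccc12 | intermediate
4 | 5-(benzyloxy)-3-(4,4,5,5-tetramethyl-1,3,2-dioxaborolan-2-yl)-1-tosyl-1H-indole | Cc1ccc(cc1)S(=O)(=O)n1cc(B2OC(C)(C)C(C)(C)O2)c2cc(OCc3ccccc3)ccc12 | intermediate
5 | 1,2,4,5-tetramethoxybenzene | COc1cc(OC)c(OC)cc1OC | starting material
6 | 1,4-dibromo-2,3,5,6-tetramethoxybenzene | COc1c(Br)c(OC)c(OC)c(Br)c1OC | intermediate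
7 | 4-methoxyacetophenone | CC(=O)c1ccc(OC)cc1 | starting material
8 | (4-bromo-2,3,5,6-tetramethoxyphenyl)lithium | [Li]c1c(OC)c(OC)c(Br)c(OC)c1OC | intermediate
9 | (±)-1-(4-bromo-2,3,5,6-tetramethoxyphenyl)-1-(4-methoxyphenyl)ethan-1-ol (racemic, formed first as its lithium alkoxide) | CC(O)(c1ccc(OC)cc1)c1c(OC)c(OC)c(Br)c(OC)c1OC | intermediate
10 | 1-bromo-2,3,5,6-tetramethoxy-4-[1-(4-methoxyphenyl)ethenyl]benzene | C=C(c1ccc(OC)cc1)c1c(OC)c(OC)c(Br)c(OC)c1OC | intermediate
11 | 5-(benzyloxy)-3-{2,3,5,6-tetramethoxy-4-[1-(4-methoxyphenyl)ethenyl]phenyl}-1-tosyl-1H-indole | C=C(c1ccc(OC)cc1)c1c(OC)c(OC)c(-c2cn(S(=O)(=O)c3ccc(C)cc3)c3ccc(OCc4ccccc4)cc23)c(OC)c1OC | intermediate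
12 | 5-(benzyloxy)-3-{4-[(E)-2-bromo-1-(4-methoxyphenyl)ethenyl]-2,3,5,6-tetramethoxyphenyl}-1-tosyl-1H-indole | Br/C=C(\c1ccc(OC)cc1)c1c(OC)c(OC)c(-c2cn(S(=O)(=O)c3ccc(C)cc3)c3ccc(OCc4ccccc4)cc23)c(OC)c1OC | intermediate
13 | 3-{4-[(E)-2-azido-1-(4-methoxyphenyl)ethenyl]-2,3,5,6-tetramethoxyphenyl}-5-(benzyloxy)-1-tosyl-1H-indole | [N-]=[N+]=N/C=C(\c1ccc(OC)cc1)c1c(OC)c(OC)c(-c2cn(S(=O)(=O)c3ccc(C)cc3)c3ccc(OCc4ccccc4)cc23)c(OC)c1OC | intermediate
14 | (±)-5-(benzyloxy)-3-{2,3,5,6-tetramethoxy-4-[2-(4-methoxyphenyl)-2H-azirin-2-yl]phenyl}-1-tosyl-1H-indole (racemic) | COc1ccc(cc1)C1(C=N1)c1c(OC)c(OC)c(-c2cn(S(=O)(=O)c3ccc(C)cc3)c3ccc(OCc4ccccc4)cc23)c(OC)c1OC | intermediate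
15 | 5-(benzyloxy)-3-[2,3,5,6-tetramethoxy-4-(6-methoxy-1H-indol-3-yl)phenyl]-1-tosyl-1H-indole | COc1ccc2c(-c3c(OC)c(OC)c(-c4cn(S(=O)(=O)c5ccc(C)cc5)c5ccc(OCc6ccccc6)cc45)c(OC)c3OC)c[nH]c2c1 | intermediate
16 | 5-(benzyloxy)-3-[2,3,5,6-tetramethoxy-4-(6-methoxy-1H-indol-3-yl)phenyl]-1H-indole | COc1ccc2c(-c3c(OC)c(OC)c(-c4c[nH]c5ccc(OCc6ccccc6)cc45)c(OC)c3OC)c[nH]c2c1 | intermediate
17 | 3-[2,3,5,6-tetramethoxy-4-(6-methoxy-1H-indol-3-yl)phenyl]-1H-indol-5-ol | COc1ccc2c(-c3c(OC)c(OC)c(-c4c[nH]c5ccc(O)cc45)c(OC)c3OC)c[nH]c2c1 | target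

**Step count**
Total step count: 11.
Longest linear sequence: 9 steps (steps 1, 2, 3, 6, 7, 8, 9, 10 and 11, starting from 1). The ring C branch (steps 4 and 5) joins at step 6.

**Steps most likely to fail**

Step 9. The azirine carries hydrogen on its C=N carbon. A hydrogen shift within the azirine/vinylnitrene manifold, or oligomerisation of the azirine, may outrun ring closure.
The fallback keeps the N1–C7a bond but makes it by palladium C–H activation in place of nitrene chemistry. It sets out from 12. A Goldberg-type N-vinylation of p-toluenesulfonamide (CuI, N,N'-dimethylethylenediamine, K2CO3, dioxane, 100 °C) should give the N-tosyl enamine F1, whose geometry equilibrates through its imine tautomer. Oxidative intramolecular C–H amination (Pd(OAc)2, Cu(OAc)2, O2, DMSO), a known entry to 3-aryl-1-sulfonylindoles from 2,2-diaryl N-sulfonyl enamines, can again only use an ortho C–H bond of the anisyl ring. It should give the bis-N-tosyl bisindole F2. The conditions of step 10 with twice the magnesium remove both sulfonyl groups, and the route is rejoined at 16.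

Step 8. Halide–azide exchange at the alkenyl bromide may be too slow at a temperature the product tolerates. Premature loss of N2 or copper-mediated reduction of the azide would then take over.
The fallback replaces the Ullmann-type exchange by an oxidative coupling that runs near room temperature. It sets out from 12. Miyaura borylation under the alkenyl halide protocol (B2pin2, PdCl2(PPh3)2, PPh3, KOPh, toluene, 50 °C) should give the alkenyl pinacol boronate F3. Chan–Lam-type azidation (NaN3, Cu(OAc)2 10 mol %, MeOH, air, rt → 40 °C) then returns to the route at 13.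

Step 5. The hindered, basic aryllithium may deprotonate the methyl ketone instead of adding to its carbonyl group, which would return debrominated arene and ketone after the quench.
The fallback uses a carbonyl partner that cannot enolise and brings in the methyl carbon separately. It sets out from 6, lithiated to 8 as before. Acylation with commercial N-methoxy-N-methyl-4-methoxybenzamide (Weinreb ketone synthesis, THF, –78 °C → 0 °C) should give the diaryl ketone F4. MeMgBr (THF, 0 °C → rt) adds to it to give the magnesium alkoxide of 9, and the same aqueous HCl quench dehydrates it, so the route is rejoined at 9 and thus at 10.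

**Further compounds**
F1 | step 9 | N-[(E)-2-{4-[5-(benzyloxy)-1-tosyl-1H-indol-3-yl]-2,3,5,6-tetramethoxyphenyl}-2-(4-methoxyphenyl)ethenyl]-4-methylbenzenesulfonamide | Cc1ccc(cc1)S(=O)(=O)N/C=C(\c1ccc(OC)cc1)c1c(OC)c(OC)c(-c2cn(S(=O)(=O)c3ccc(C)cc3)c3ccc(OCc4ccccc4)cc23)c(OC)c1OC
F2 | step 9 | 5-(benzyloxy)-3-[2,3,5,6-tetramethoxy-4-(6-methoxy-1-tosyl-1H-indol-3-yl)phenyl]-1-tosyl-1H-indole | COc1ccc2c(-c3c(OC)c(OC)c(-c4cn(S(=O)(=O)c5ccc(C)cc5)c5ccc(OCc6ccccc6)cc45)c(OC)c3OC)cn(S(=O)(=O)c3ccc(C)cc3)c2c1
F3 | step 8 | 5-(benzyloxy)-3-{2,3,5,6-tetramethoxy-4-[(E)-1-(4-methoxyphenyl)-2-(4,4,5,5-tetramethyl-1,3,2-dioxaborolan-2-yl)ethenyl]phenyl}-1-tosyl-1H-indole | CC1(C)OB(/C=C(\c2ccc(OC)cc2)c2c(OC)c(OC)c(-c3cn(S(=O)(=O)c4ccc(C)cc4)c4ccc(OCc5ccccc5)cc34)c(OC)c2OC)OC1(C)C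
F4 | step 5 | (4-bromo-2,3,5,6-tetramethoxyphenyl)(4-methoxyphenyl)methanone | O=C(c1ccc(OC)cc1)c1c(OC)c(OC)c(Br)c(OC)c1OC
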